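You read each flask at 8.0 h, so count by hand what that time allows before you run anything.

| setting | west | north-east | north-west | south-east |
|---|---|---|---|---|
| starting complex | 0.10 M | 0.10 M (fed, over 3.0 h) | 0.10 M | 0.10 M (in portions, 3, over 3.0 h) |
| incoming ligand | 0.180 M | 0.180 M | 0.180 M (fed, over 3.0 h) | 0.180 M |
| temperature | 25 °C |  | 25 °C | 25 °C |
| time | 8.0 h | 8.0 h | 8.0 h | 8.0 h |
| remark | everything together at the start | the addition at −15 °C, then warmed to 25 °C; the feed brings no volume worth counting | all else is in the flask from the start; the feed brings no volume worth counting | first portion at the start, last at 3.0 h |

    complex with two exchanged + incoming ligand → leaving ligand + complex with three exchanged (k1 = 0.152 L mol⁻¹ min⁻¹, Ea1 = 66.0 kJ mol⁻¹)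
    complex with one exchanged + incoming ligand → leaving ligand + complex with two exchanged (k2 = 0.0374 L mol⁻¹ min⁻¹, Ea2 = 57.0 kJ mol⁻¹)
    starting complex + incoming ligand → leaving ligand + complex with one exchanged (k3 = 0.0582 L mol⁻¹ min⁻¹, Ea3 = 58.0 kJ mol⁻¹)
    complex with three exchanged ⇌ isomer of the product (K4 = 3.0, k4 = 0.00292 min⁻¹, Ea4 = 101 kJ mol⁻¹, ΔH4 = −24.0 kJ mol⁻¹)
    (constants at 25 °C)

- at 25 °C the constants are as listed, elsewhere as the activation energies and enthalpies make them

- which flask leads in amount of complex with three exchanged, in percent of the starting complex charged ("all alike" within 1.5 percentage points) (west / north-east / north-west / south-east / all alike)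
- how much complex with three exchanged is there at the end, in percent of the starting complex charged: west
- how much complex with three exchanged is there at the end, in percent of the starting complex charged: north-east
- how much complex with three exchanged is there at the end, in percent of the starting complex charged: north-west
- how much complex with three exchanged is there at the end, in percent of the starting complex charged: south-east

The incoming ligand is the limiting reagent: its charge gives 1.80 exchanges per starting complex, fewer than the 3 of a full exchange. Take a pseudo-first-order lifetime for it, as if [starting complex] stayed at its charge and every form of the complex reacted at the rate constant of the first exchange: 2.86 h. Then integrate [incoming ligand] over time and multiply by the rate constant of the first exchange. For west this gives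

N = ([incoming ligand] charged / [starting complex] charged) × (1 − exp(−t / lifetime)) = 1.69

This is the turnover count: the exposure of a complex to ligand, in units of the first exchange. From it, for west:

starting complex left = exp(−N) = 18.5%
complex with one exchanged, with k2/k3 = 0.643: 42.8%
complex with two exchanged, with k2/k1 = 0.246: 10.5%

The last line treats that complex as steady, since in west its half-life by step 1 alone, with the other concentrations as charged, is 0.42 h, shorter than the 1.7 h of complex with one exchanged by step 2 alone.

Two ways now give the pool of complex with three exchanged plus isomer:

counting complexes: 28.2%
counting ligand, with N as exchanges made: 35.0%

They part by 6.8 percentage points. Which one cheats? At this reckoned mix for the end of west, ligand goes at 0.735 of the pace the lifetime assumes. So the ligand count spends too much and stands high. The slower loss also means more exposure than N, so the complex count stands low. I take the middle, 31.6%.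

The pool relaxes towards the isomer with lifetime 4.28 h. I give the pool a mean age of 4.00 h, which leaves 54.5% of it unisomerised. West: 17.2%.

I count north-west and south-east as batches with 6.50 h of time, and north-east as a batch starting at the warming, with 5.00 h. Then N is 1.61 and 1.49. The pools are 29.1% and 24.8%, and the unisomerised shares are 60.1% and 66.8%. The smaller pool keeps the larger share. North-west: 17.5%. South-east: 17.5%. North-east: 16.6%. My widest gap is 0.9 points, inside the margin of 1.5 points, so I say all alike.

The forecast says all alike, with 18.3% west, 17.9% north-east, 18.3% north-west and 18% south-east, on the ground that “the flasks that make more of it sooner also lose more to the isomer”.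

The simulation gives 18.0% west, 17.6% north-east, 18.4% north-west and 18.2% south-east, so the answer is all alike.

Put N back on west: exp(−N) was 18.5%, and west holds 15% of its starting complex at 8.00 h. Now take south-east with 0.31 M of incoming ligand, time held. Its turnover count is 2.78, so 6.21% of the starting complex should remain. The same two counts, with the share 60.1%, give 40.6% complex with three exchanged. The south-east flask with that charge ends with 5.21% starting complex and 37.3% complex with three exchanged.

(Its constants are assumed; the flask was simulated.)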